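## Retrosynthetic overview
1. The last C–C bond is C1'–C2' of the side chain: an (S)-chromen-2-ylmethyl triflate plus lithiated all-E-octaprenyl phenyl sulfone, followed by Pd/hydride desulfonylation and phenol desilylation.
2. The C40 sulfone comes from two geranylgeraniol halves, a C20 allylic sulfone and a C20 ω-allylic bromide (terminal SeO2 oxidation), joined by sulfone alkylation and desulfonylation.
3. The only stereocentre (C2) comes from a lipase-catalysed desymmetrisation of a prochiral 2H-chromene-2,2-dimethanol. The acetylated arm is later reduced to CH3 and the other arm becomes CH2OTf.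
4. The prochiral chromene comes from mono-silylated 2,3-dimethylhydroquinone and (2,2-dimethyl-1,3-dioxan-5-ylidene)acetaldehyde (ortho-aldol, o-quinone methide, oxa-6π closure).
5. Ring order: the benzene ring is bought, and the pyran ring is the only ring built (step 5), before the stereocentre and the chain. The dioxane is a temporary protecting ring, opened in step 6.

Assumption: the lipase acetylates the same enantiotopic CH2OH arm of the chromene-2,2-dimethanol as in the closely related 6-O-protected chroman-2,2-dimethanols, giving the (S)-monoacetate. The sense is confirmed by correlation before going on.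

## Route

Step 1
Reactants: 1 2,3-dimethylhydroquinone
Product: 2 2,3-dimethyl-4-(triisopropylsilyloxy)phenol
Conditions: TIPSCl (0.5 equiv vs 1), imidazole, DMF, 0 °C to rt; excess 1 recovered
Reagents that add atoms: triisopropylsilyl chloride, CC(C)[Si](Cl)(C(C)C)C(C)C
Why: Silyl ether formation on a C2-symmetric hydroquinone used in excess gives one possible mono-ether, and aryl-OTIPS survives every later step until fluoride.

Step 2
Reactants: 3 2,2-dimethyl-1,3-dioxan-5-one
Product: 4 ethyl 2-(2,2-dimethyl-1,3-dioxan-5-ylidene)acetate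
Conditions: Ph3P=CHCO2Et, CH2Cl2, rt
Reagents that add atoms: (carbethoxymethylene)triphenylphosphorane, CCOC(=O)C=P(c1ccccc1)(c1ccccc1)c1ccccc1
Why: Wittig olefination with a neutral stabilised ylide works on this α,α'-dioxygenated (activated) ketone without enolisation, and the symmetric ketone gives no E/Z issue.

Step 3
Reactants: 4 ethyl 2-(2,2-dimethyl-1,3-dioxan-5-ylidene)acetate
Product: 5 2-(2,2-dimethyl-1,3-dioxan-5-ylidene)ethanol
Conditions: DIBAL-H (2.2 equiv), CH2Cl2, −78 to 0 °C; Na2SO4·10H2O quench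
Reagents that add atoms: none
Why: DIBAL-H 1,2-reduction of an enoate gives the allylic alcohol cleanly, and the non-acidic quench keeps the acetonide.

Step 4
Reactants: 5 2-(2,2-dimethyl-1,3-dioxan-5-ylidene)ethanol
Product: 6 2-(2,2-dimethyl-1,3-dioxan-5-ylidene)acetaldehyde
Conditions: activated MnO2, CH2Cl2, rt
Reagents that add atoms: none
Why: MnO2 allylic oxidation is neutral, selective for the allylic alcohol and stops at the enal.

Step 5
Reactants: 2 2,3-dimethyl-4-(triisopropylsilyloxy)phenol; 6 2-(2,2-dimethyl-1,3-dioxan-5-ylidene)acetaldehyde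
Product: 9 2',2',7,8-tetramethyl-6-(triisopropylsilyloxy)spiro[chromene-2,5'-[1,3]dioxane], via titanium(IV) aryloxide 7 (not isolated), via o-quinone methide 8 (not isolated)
Conditions: Ti(OEt)4 (0.25 equiv), toluene, distil off EtOH; then 6 (1.1 equiv), reflux
Reagents that add atoms: none
Why: In this metal-phenoxide-directed ortho-aldol, dehydration and oxa-6π electrocyclisation sequence the Ti-bound enal is delivered to the only free ortho carbon, and C2 is still prochiral so no stereochemistry is at stake.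

Step 6
Reactants: 9 spiro-acetonide chromene
Product: 10 [7,8-dimethyl-6-(triisopropylsilyloxy)-2H-chromene-2,2-diyl]dimethanol
Conditions: AcOH/H2O/THF (3:1:1), 40 °C
Reagents that add atoms: none
Why: Mild acid-catalysed acetal hydrolysis frees the prochiral 1,3-diol while aryl-OTIPS and the chromene are untouched.

Step 7
Reactants: 10 [7,8-dimethyl-6-(triisopropylsilyloxy)-2H-chromene-2,2-diyl]dimethanol
Product: 11 [(2S)-2-(hydroxymethyl)-7,8-dimethyl-6-(triisopropylsilyloxy)-2H-chromen-2-yl]methyl acetate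
Conditions: lipase (Candida antarctica lipase B, immobilised; serine hydrolase, EC 3.1.1.3), vinyl acetate (5 equiv), MTBE, 25 °C; stop at full consumption of 10 (5–10 % diacetate)
Reagents that add atoms: vinyl acetate, CC(=O)OC=C
Why: In this lipase-catalysed enantiotopic-group-selective transesterification (desymmetrisation) the chiral active site tells the ring-O side from the ring-C3 side and acetylates one CH2OH only, which sets C2 as S catalytically from an achiral diol, and slight over-acylation removes the minor enantiomer and raises the ee.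

Step 8
Reactants: 11 (S)-monoacetate
Product: 12 [(2R)-2-[(tert-butyldimethylsilyloxy)methyl]-7,8-dimethyl-6-(triisopropylsilyloxy)-2H-chromen-2-yl]methyl acetate
Conditions: TBSOTf, 2,6-lutidine, CH2Cl2, −78 to 0 °C
Reagents that add atoms: tert-butyldimethylsilyl triflate, CC(C)(C)[Si](C)(C)OS(=O)(=O)C(F)(F)F
Why: Fast low-temperature silylation with a non-nucleophilic base caps the hindered free arm before any 1,3-acyl migration (which would racemise) can occur, and the descriptor changes to R by CIP ranking only.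

Step 9
Reactants: 12 (R)-silyl ether acetate
Product: 13 [(2R)-2-[(tert-butyldimethylsilyloxy)methyl]-7,8-dimethyl-6-(triisopropylsilyloxy)-2H-chromen-2-yl]methanol
Conditions: DIBAL-H (2.5 equiv), CH2Cl2, −78 °C; Na2SO4·10H2O quench
Reagents that add atoms: none
Why: Reductive deacetylation goes through a cold aluminium alkoxide and avoids the free basic alkoxide that could trigger O-to-O silyl migration and loss of ee.

Step 10
Reactants: 13 (R)-mono-TBS diol
Product: 15 (2S)-2-[(tert-butyldimethylsilyloxy)methyl]-2,7,8-trimethyl-6-(triisopropylsilyloxy)-2H-chromene, via primary triflate 14 (not isolated)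
Conditions: Tf2O, 2,6-lutidine, CH2Cl2, −78 °C; rapid cold filtration, solvent swap; LiEt3BH (3 equiv), THF, 0 °C to rt
Reagents that add atoms: none
Why: In this triflation and Super-Hydride SN2 deoxygenation the very nucleophilic Et3BH− displaces even a neopentyl-type triflate, the silyl-protected second arm cannot close to an achiral oxetane, and no bond to C2 is touched.

Step 11
Reactants: 15 (S)-TBS ether
Product: 16 [(2S)-2,7,8-trimethyl-6-(triisopropylsilyloxy)-2H-chromen-2-yl]methanol
Conditions: HF·pyridine, pyridine, THF, 0 °C to rt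
Reagents that add atoms: none
Why: Buffered acidic fluoride cleaves the alkyl TBS ether much faster than the bulky aryl TIPS ether and is too weakly acidic to ionise the allylic C2–O bond.

Step 12
Reactants: 17 (2E,6E,10E)-geranylgeraniol
Product: 19 (2E,6E,10E)-geranylgeranyl phenyl sulfone, via geranylgeranyl bromide 18 (not isolated)
Conditions: PBr3 (0.4 equiv), Et2O, 0 °C; crude bromide, PhSO2Na, DMF, rt
Reagents that add atoms: sodium benzenesulfinate, [Na+].[O-]S(=O)c1ccccc1
Why: SN2 bromination of the primary allylic alcohol followed by S-alkylation of sulfinate proceeds without allylic transposition or E/Z loss.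

Step 13
Reactants: 17 (2E,6E,10E)-geranylgeraniol
Product: 20 (2E,6E,10E)-geranylgeranyl tert-butyldiphenylsilyl ether
Conditions: TBDPSCl, imidazole, CH2Cl2, rt
Reagents that add atoms: tert-butyldiphenylsilyl chloride, CC(C)(C)[Si](Cl)(c1ccccc1)c1ccccc1
Why: The achiral TBDPS ether tolerates SeO2/TBHP, sulfone carbanions and Pd/hydride, and it is not a leaving group for Pd(0).

Step 14
Reactants: 20 geranylgeranyl TBDPS ether
Product: 21 (2E,6E,10E,14E)-16-(tert-butyldiphenylsilyloxy)-2,6,10,14-tetramethylhexadeca-2,6,10,14-tetraen-1-ol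
Conditions: SeO2 (0.1 equiv), t-BuOOH (2.5 equiv), salicylic acid (0.1 equiv), CH2Cl2, 0 °C to rt; stop at about 60 % conversion, recycle 20
Reagents that add atoms: tert-butyl hydroperoxide, CC(C)(C)OO
Why: Catalytic SeO2 allylic oxidation (ene reaction then [2,3]-shift) prefers the terminal gem-dimethyl alkene and delivers only the E-CH2OH.

Step 15
Reactants: 21 ω-hydroxy C20 silyl ether
Product: 22 (2E,6E,10E,14E)-16-bromo-3,7,11,15-tetramethylhexadeca-2,6,10,14-tetraen-1-yl tert-butyldiphenylsilyl ether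
Conditions: CBr4, PPh3, CH2Cl2, −20 to 0 °C
Reagents that add atoms: carbon tetrabromide, BrC(Br)(Br)Br
Why: The Appel reaction converts the primary allylic alcohol to the bromide under neutral conditions, so the silyl ether and the alkene geometry stay intact.

Step 16
Reactants: 19 geranylgeranyl phenyl sulfone; 22 C20 ω-bromide
Product: 24 (all-E)-17-(phenylsulfonyl)octaprenyl tert-butyldiphenylsilyl ether (racemic at C17), via lithiated sulfone 23 (not isolated)
Conditions: n-BuLi (1.05 equiv), THF/DMPU, −78 °C; then 22, −78 to −20 °C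
Reagents that add atoms: none
Why: Alkylation of an allylic sulfone carbanion with an allylic bromide (Biellmann/Julia-type head-to-tail coupling) is α-selective and SN2, so all alkenes stay E, and the transient C17 centre is erased in step 17.

Step 17
Reactants: 24 C40 sulfone
Product: 25 (all-E)-octaprenyl tert-butyldiphenylsilyl ether
Conditions: PdCl2(dppp) (5 mol %), LiEt3BH (2.5 equiv), THF, 0 °C to rt
Reagents that add atoms: none
Why: In this Pd-catalysed hydride desulfonylation the π-allyl-Pd intermediate takes hydride at its less substituted terminus, which keeps the position and E-geometry of the trisubstituted alkene.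

Step 18
Reactants: 25 octaprenyl TBDPS ether
Product: 26 (all-E)-octaprenol
Conditions: TBAF, THF, rt
Reagents that add atoms: none
Why: Fluoride-driven desilylation does not affect the eight isolated alkenes.

Step 19
Reactants: 26 (all-E)-octaprenol
Product: 28 (all-E)-octaprenyl phenyl sulfone, via octaprenyl bromide 27 (not isolated)
Conditions: PBr3 (0.4 equiv), Et2O, 0 °C; crude bromide, PhSO2Na, DMF/THF, rt
Reagents that add atoms: sodium benzenesulfinate, [Na+].[O-]S(=O)c1ccccc1
Why: This is the same SN2 bromination and sulfinate S-alkylation as in step 12, with retention of the 2E-alkene.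

Step 20
Reactants: 16 (S)-chromen-2-ylmethanol
Product: 29 [(2S)-2,7,8-trimethyl-6-(triisopropylsilyloxy)-2H-chromen-2-yl]methyl triflate
Conditions: Tf2O, 2,6-lutidine, CH2Cl2, −78 to −20 °C; cold short silica plug, used at once
Reagents that add atoms: triflic anhydride, O=S(=O)(OS(=O)(=O)C(F)(F)F)C(F)(F)F
Why: O-Triflation gives the only leaving group reactive enough for substitution next to the quaternary C2, and with no β-hydrogen no elimination is possible.

Step 21
Reactants: 28 octaprenyl phenyl sulfone; 29 (S)-triflate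
Product: 31 (2R)-2-[(all-E)-4,8,12,16,20,24,28,32-octamethyl-2-(phenylsulfonyl)tritriaconta-3,7,11,15,19,23,27,31-octaen-1-yl]-2,7,8-trimethyl-6-(triisopropylsilyloxy)-2H-chromene (epimers at C2'), via lithiated octaprenyl sulfone 30 (not isolated)
Conditions: 28 (1.5 equiv), n-BuLi (1.45 equiv), THF/DMPU, −78 °C; then 29, −78 to 0 °C
Reagents that add atoms: none
Why: SN2 alkylation of the soft sulfone carbanion by the primary triflate is the union established for chroman-2-ylmethyl triflates, C2 is a spectator (R by CIP ranking only), and the C2' epimers converge in step 22.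

Step 22
Reactants: 31 coupled sulfone
Product: 32 (2R)-O-triisopropylsilyl-plastochromenol-8
Conditions: PdCl2(dppp) (10 mol %), LiEt3BH (3 equiv), THF, 0 °C to rt, dark
Reagents that add atoms: none
Why: Pd-catalysed hydride desulfonylation gives the 3'E-alkene as in step 17, while the ring C2–O bond lies nearly in the nodal plane of the C3=C4 π-system at a quaternary carbon and therefore does not ionise to a π-allyl complex.

Step 23
Reactants: 32 O-TIPS-plastochromenol-8
Product: 33 plastochromenol-8, (2R)-2,7,8-trimethyl-2-[(3E,7E,11E,15E,19E,23E,27E)-4,8,12,16,20,24,28,32-octamethyltritriaconta-3,7,11,15,19,23,27,31-octaen-1-yl]-2H-chromen-6-ol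
Conditions: TBAF/AcOH (1:1, 1.5 equiv), THF, 0 °C, argon, dim light
Reagents that add atoms: none
Why: Buffered fluoride desilylation frees the phenol at 0 °C without acid, strong base, heat or UV, so neither the polyene nor the photolabile C2 stereocentre of the 2H-chromene is disturbed.

## Compound list
1 | 2,3-dimethylhydroquinone | Cc1c(C)c(O)ccc1O | starting material
2 | 2,3-dimethyl-4-(triisopropylsilyloxy)phenol | Cc1c(O)ccc(O[Si](C(C)C)(C(C)C)C(C)C)c1C | intermediate
3 | 2,2-dimethyl-1,3-dioxan-5-one | CC1(C)OCC(=O)CO1 | starting material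
4 | ethyl 2-(2,2-dimethyl-1,3-dioxan-5-ylidene)acetate | CCOC(=O)C=C1COC(C)(C)OC1 | intermediate
5 | 2-(2,2-dimethyl-1,3-dioxan-5-ylidene)ethanol | OCC=C1COC(C)(C)OC1 | intermediate
6 | 2-(2,2-dimethyl-1,3-dioxan-5-ylidene)acetaldehyde | O=CC=C1COC(C)(C)OC1 | intermediate
7 | titanium(IV) tetrakis[2,3-dimethyl-4-(triisopropylsilyloxy)phenoxide] | [Ti](Oc1ccc(O[Si](C(C)C)(C(C)C)C(C)C)c(C)c1C)(Oc1ccc(O[Si](C(C)C)(C(C)C)C(C)C)c(C)c1C)(Oc1ccc(O[Si](C(C)C)(C(C)C)C(C)C)c(C)c1C)Oc1ccc(O[Si](C(C)C)(C(C)C)C(C)C)c(C)c1C | intermediate (not isolated)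
8 | o-quinone methide, 6-[2-(2,2-dimethyl-1,3-dioxan-5-ylidene)ethylidene]-2,3-dimethyl-4-(triisopropylsilyloxy)cyclohexa-2,4-dienone | O=C1C(C)=C(C)C(O[Si](C(C)C)(C(C)C)C(C)C)=CC1=CC=C1COC(C)(C)OC1 | intermediate (not isolated)
9 | 2',2',7,8-tetramethyl-6-(triisopropylsilyloxy)spiro[chromene-2,5'-[1,3]dioxane] | CC1(C)OCC2(CO1)C=Cc1cc(O[Si](C(C)C)(C(C)C)C(C)C)c(C)c(C)c1O2 | intermediate
10 | [7,8-dimethyl-6-(triisopropylsilyloxy)-2H-chromene-2,2-diyl]dimethanol | OCC1(CO)C=Cc2cc(O[Si](C(C)C)(C(C)C)C(C)C)c(C)c(C)c2O1 | intermediate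
11 | (S)-monoacetate | OC[C@]1(COC(C)=O)C=Cc2cc(O[Si](C(C)C)(C(C)C)C(C)C)c(C)c(C)c2O1 | intermediate
12 | (R)-TBS ether acetate | CC(C)(C)[Si](C)(C)OC[C@]1(COC(C)=O)C=Cc2cc(O[Si](C(C)C)(C(C)C)C(C)C)c(C)c(C)c2O1 | intermediate
13 | (R)-mono-TBS diol | CC(C)(C)[Si](C)(C)OC[C@]1(CO)C=Cc2cc(O[Si](C(C)C)(C(C)C)C(C)C)c(C)c(C)c2O1 | intermediate
14 | (S)-triflate of 13 | CC(C)(C)[Si](C)(C)OC[C@]1(COS(=O)(=O)C(F)(F)F)C=Cc2cc(O[Si](C(C)C)(C(C)C)C(C)C)c(C)c(C)c2O1 | intermediate (not isolated)
15 | (2S)-2-[(TBS-oxy)methyl]-2,7,8-trimethyl-6-(TIPS-oxy)-2H-chromene | CC(C)(C)[Si](C)(C)OC[C@]1(C)C=Cc2cc(O[Si](C(C)C)(C(C)C)C(C)C)c(C)c(C)c2O1 | intermediate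
16 | [(2S)-2,7,8-trimethyl-6-(TIPS-oxy)-2H-chromen-2-yl]methanol | OC[C@]1(C)C=Cc2cc(O[Si](C(C)C)(C(C)C)C(C)C)c(C)c(C)c2O1 | intermediate
17 | (2E,6E,10E)-geranylgeraniol | CC(C)=CCC/C(C)=C/CC/C(C)=C/CC/C(C)=C/CO | starting material
18 | geranylgeranyl bromide | CC(C)=CCC/C(C)=C/CC/C(C)=C/CC/C(C)=C/CBr | intermediate (not isolated)
19 | geranylgeranyl phenyl sulfone | CC(C)=CCC/C(C)=C/CC/C(C)=C/CC/C(C)=C/CS(=O)(=O)c1ccccc1 | intermediate
20 | geranylgeranyl TBDPS ether | CC(C)=CCC/C(C)=C/CC/C(C)=C/CC/C(C)=C/CO[Si](c1ccccc1)(c1ccccc1)C(C)(C)C | intermediate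
21 | ω-(E)-hydroxy C20 TBDPS ether | OC/C(C)=C/CC/C(C)=C/CC/C(C)=C/CC/C(C)=C/CO[Si](c1ccccc1)(c1ccccc1)C(C)(C)C | intermediate
22 | ω-(E)-bromo C20 TBDPS ether | BrC/C(C)=C/CC/C(C)=C/CC/C(C)=C/CC/C(C)=C/CO[Si](c1ccccc1)(c1ccccc1)C(C)(C)C | intermediate
23 | α-lithio geranylgeranyl phenyl sulfone | CC(C)=CCC/C(C)=C/CC/C(C)=C/CC/C(C)=C/C([Li])S(=O)(=O)c1ccccc1 | intermediate (not isolated)
24 | 17-(phenylsulfonyl)octaprenyl TBDPS ether | CC(C)=CCC/C(C)=C/CC/C(C)=C/CC/C(C)=C/C(S(=O)(=O)c1ccccc1)C/C(C)=C/CC/C(C)=C/CC/C(C)=C/CC/C(C)=C/CO[Si](c1ccccc1)(c1ccccc1)C(C)(C)C | intermediate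
25 | (all-E)-octaprenyl TBDPS ether | CC(C)=CCC/C(C)=C/CC/C(C)=C/CC/C(C)=C/CC/C(C)=C/CC/C(C)=C/CC/C(C)=C/CC/C(C)=C/CO[Si](c1ccccc1)(c1ccccc1)C(C)(C)C | intermediate
26 | (all-E)-octaprenol | CC(C)=CCC/C(C)=C/CC/C(C)=C/CC/C(C)=C/CC/C(C)=C/CC/C(C)=C/CC/C(C)=C/CC/C(C)=C/CO | intermediate
27 | (all-E)-octaprenyl bromide | CC(C)=CCC/C(C)=C/CC/C(C)=C/CC/C(C)=C/CC/C(C)=C/CC/C(C)=C/CC/C(C)=C/CC/C(C)=C/CBr | intermediate (not isolated)
28 | (all-E)-octaprenyl phenyl sulfone | CC(C)=CCC/C(C)=C/CC/C(C)=C/CC/C(C)=C/CC/C(C)=C/CC/C(C)=C/CC/C(C)=C/CC/C(C)=C/CS(=O)(=O)c1ccccc1 | intermediate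
29 | (S)-chromen-2-ylmethyl triflate | FC(F)(F)S(=O)(=O)OC[C@]1(C)C=Cc2cc(O[Si](C(C)C)(C(C)C)C(C)C)c(C)c(C)c2O1 | intermediate
30 | α-lithio octaprenyl phenyl sulfone | CC(C)=CCC/C(C)=C/CC/C(C)=C/CC/C(C)=C/CC/C(C)=C/CC/C(C)=C/CC/C(C)=C/CC/C(C)=C/C([Li])S(=O)(=O)c1ccccc1 | intermediate (not isolated)
31 | (2R)-coupled 2'-sulfone | CC(C)=CCC/C(C)=C/CC/C(C)=C/CC/C(C)=C/CC/C(C)=C/CC/C(C)=C/CC/C(C)=C/CC/C(C)=C/C(S(=O)(=O)c1ccccc1)C[C@]1(C)C=Cc2cc(O[Si](C(C)C)(C(C)C)C(C)C)c(C)c(C)c2O1 | intermediate
32 | (2R)-O-TIPS-plastochromenol-8 | CC(C)=CCC/C(C)=C/CC/C(C)=C/CC/C(C)=C/CC/C(C)=C/CC/C(C)=C/CC/C(C)=C/CC/C(C)=C/CC[C@]1(C)C=Cc2cc(O[Si](C(C)C)(C(C)C)C(C)C)c(C)c(C)c2O1 | intermediate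
33 | plastochromenol-8 (2R) | CC(C)=CCC/C(C)=C/CC/C(C)=C/CC/C(C)=C/CC/C(C)=C/CC/C(C)=C/CC/C(C)=C/CC/C(C)=C/CC[C@]1(C)C=Cc2cc(O)c(C)c(C)c2O1 | target

## Step count and weak points
Total steps: 23. Longest linear sequence: 14 steps (3 to 33 through steps 2–11 and 20–23).

**Step 5 (chromene annulation).** The γ,γ'-dioxygenated enal 6 may polymerise or react sluggishly with the ortho-methyl phenoxide. The fallback sets out from 2 and 3 and returns at 9.
- Compound 2 is ortho-formylated (MgCl2, Et3N, paraformaldehyde, MeCN, reflux) to 2-hydroxy-3,4-dimethyl-5-(triisopropylsilyloxy)benzaldehyde F1.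
- Compound 3 is treated with bromomethylenetriphenylphosphorane (from Ph3PCH2Br bromide and KOt-Bu, THF, −78 °C) to give 5-(bromomethylidene)-2,2-dimethyl-1,3-dioxane F2.
- Br/Li exchange on F2 (t-BuLi, Et2O, −78 °C) and addition of 2.2 equiv of the alkenyllithium to F1 gives the racemic o-hydroxybenzylic allylic alcohol 2-[2-(2,2-dimethyl-1,3-dioxan-5-ylidene)-1-hydroxyethyl]-5,6-dimethyl-4-(triisopropylsilyloxy)phenol F3.
- F3 loses water on warming in toluene with catalytic PPTS (through 8) and closes to 9.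

**Step 7 (lipase desymmetrisation).** The chromene diol is a new substrate, so the acylation may be slow or of low ee, or it may go to the other arm. The fallback sets out from 10 and returns at 11.
- Compound 10 is peracetylated (Ac2O, pyridine) to the achiral [7,8-dimethyl-6-(triisopropylsilyloxy)-2H-chromene-2,2-diyl]dimethyl diacetate F4.
- The direction of the enzymatic reaction is then reversed to a lipase-catalysed enantiotopic-group-selective mono-hydrolysis (pH 7 phosphate buffer/MTBE, 25 °C).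
- The hydrolase removes the acetate from the arm it prefers and leaves the acetate on the other arm. A lipase that gives the enantiomer of 11 in the acylation mode therefore gives 11 in the hydrolysis mode.
- Candida antarctica B and Burkholderia cepacia lipases are both tested in the two modes, and the combination giving 11 in the highest ee is kept.

**Step 14 (terminal SeO2 oxidation).** Four similar trisubstituted alkenes compete and over-oxidation occurs, so the yield may be poor. The fallback sets out from 20 and returns at 21.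
- NBS in THF/H2O (0 °C) gives the terminal bromohydrin 14-bromo-15-hydroxy-14,15-dihydrogeranylgeranyl TBDPS ether F5.
- K2CO3/MeOH closes it to the 14,15-epoxygeranylgeranyl TBDPS ether F6.
- H5IO6 (THF/Et2O, 0 °C) cleaves it to (4E,8E,12E)-14-(tert-butyldiphenylsilyloxy)-4,8,12-trimethyltetradeca-4,8,12-trienal F7.
- An E-selective Wittig reaction with Ph3P=C(CH3)CO2Et gives ethyl (2E,6E,10E,14E)-16-(tert-butyldiphenylsilyloxy)-2,6,10,14-tetramethylhexadeca-2,6,10,14-tetraenoate F8.
- DIBAL-H (−78 °C) reduces F8 to 21.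

## Further compounds
F1 | step 5 | 2-hydroxy-3,4-dimethyl-5-(triisopropylsilyloxy)benzaldehyde | O=Cc1cc(O[Si](C(C)C)(C(C)C)C(C)C)c(C)c(C)c1O
F2 | step 5 | 5-(bromomethylidene)-2,2-dimethyl-1,3-dioxane | BrC=C1COC(C)(C)OC1
F3 | step 5 | 2-[2-(2,2-dimethyl-1,3-dioxan-5-ylidene)-1-hydroxyethyl]-5,6-dimethyl-4-(triisopropylsilyloxy)phenol (racemic) | OC(C=C1COC(C)(C)OC1)c1cc(O[Si](C(C)C)(C(C)C)C(C)C)c(C)c(C)c1O
F4 | step 7 | [7,8-dimethyl-6-(triisopropylsilyloxy)-2H-chromene-2,2-diyl]dimethyl diacetate | CC(=O)OCC1(COC(C)=O)C=Cc2cc(O[Si](C(C)C)(C(C)C)C(C)C)c(C)c(C)c2O1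
F5 | step 14 | 14-bromo-15-hydroxy-14,15-dihydrogeranylgeranyl TBDPS ether (racemic) | CC(C)(O)C(Br)CC/C(C)=C/CC/C(C)=C/CC/C(C)=C/CO[Si](c1ccccc1)(c1ccccc1)C(C)(C)C
F6 | step 14 | 14,15-epoxygeranylgeranyl TBDPS ether (racemic) | CC1(C)OC1CC/C(C)=C/CC/C(C)=C/CC/C(C)=C/CO[Si](c1ccccc1)(c1ccccc1)C(C)(C)C
F7 | step 14 | (4E,8E,12E)-14-(tert-butyldiphenylsilyloxy)-4,8,12-trimethyltetradeca-4,8,12-trienal | O=CCC/C(C)=C/CC/C(C)=C/CC/C(C)=C/CO[Si](c1ccccc1)(c1ccccc1)C(C)(C)C
F8 | step 14 | ethyl (2E,6E,10E,14E)-16-(tert-butyldiphenylsilyloxy)-2,6,10,14-tetramethylhexadeca-2,6,10,14-tetraenoate | CCOC(=O)/C(C)=C/CC/C(C)=C/CC/C(C)=C/CC/C(C)=C/CO[Si](c1ccccc1)(c1ccccc1)C(C)(C)C
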